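**Assumption (chemistry):** di-tert-butyl squarate 8 is treated as a purchasable squaric acid diester. The central ring of the target is numbered C1–C6, with benzoates on C1 and C2, aryl rings on C3 and C6, and free hydroxyls on C4 and C5.

## The problem

Compound 23 is a p-terphenyl whose central benzene ring is fully substituted: C1 and C2 carry benzoate esters, C3 and C6 carry 4-hydroxyphenyl rings, and C4 and C5 carry free hydroxyls. It has no stereocentre and no hindered axis to control, since the outer rings are para-substituted, so the task is one of regiochemistry alone. The four ring oxygens form two adjacent pairs that become equivalent in any symmetric or fully deprotected precursor, so a late selective benzoylation of a tetraol cannot be relied on and the two pairs must be told apart by the way the ring is made. Aryl benzoates do not tolerate strong base, nucleophiles or hard Lewis acids, and the catechol and hydroquinone stages oxidise readily to quinones. The esters should therefore come late, the last unmasking should be neutral, and free polyphenols should be handled briefly and without air. The feature that opens a way is the pattern along the ring: C5–C6–C1–C2 read O, aryl, O, O, which is the substitution of an aryl semisquarate after a carbon nucleophile has added to one ring carbonyl, and C3–C4 read aryl, O, which is a 1-aryl-2-alkoxyvinyl group. The two pieces meet at the C4–C5 bond between two oxygen-bearing carbons, the bond that a ketene carbon and an enol ether terminus make in a 6π closure, and the four oxygens then come from four different functions: ketene, enol ether, vinylogous ester and carbinol.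

## Retrosynthesis

**23 ⇒ 22.** The four phenolic O–H bonds at C4, C5 and the two outer rings are traced back to benzyl ethers in tetrabenzyl ether dibenzoate 22. Hydrogenolysis is neutral, leaves aryl benzoates alone, and unmasks all four phenols in one operation. Silyl or acetal masks would need fluoride or acid in the presence of the esters. The forward step only has to avoid transesterification, so a non-alcoholic solvent is used.

**22 ⇒ 21 ⇒ 19 ⇒ 18.** The two acyl C–O bonds at C1 and C2 are cut to give catechol 21. This catechol is reached from fully protected arene 19, in which C1 carries a tert-butyl ether, C2 a silyl ether, and C4/C5 benzyl ethers. Acid followed by fluoride removes exactly the two groups on C1/C2 (via silyloxyphenol 20) and leaves every benzyl ether. Arene 19 comes from phenol 18 by benzylation of its single free hydroxyl at C5. After that step, C4/C5 and the outer phenols share one protecting group and C1/C2 are the only oxygens that acid and fluoride can free.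

**18 ⇒ 15 (key disconnection).** The C4–C5 bond is cut. Phenol 18 is the tautomer of cyclohexadienone 17, which opens in the retro sense to dienylketene 16, which in turn closes to cyclobutenone 15. This cut is preferred over biaryl disconnections at C3 and C6, because cross-couplings onto a preformed hexasubstituted dihalobenzene would leave the four oxygens undifferentiated. In 15 every substituent of the future ring is already in place and the four oxygens are chemically distinct. The forward reaction requires only heat and inward rotation of the alkenyl group during ring opening.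

**15 ⇒ 12 + 6.** The bond between the carbinol carbon (future C2) and the vinyl carbon (future C3) is cut, together with the O–Si bond. Vinyllithium 13, made from bromo enol ether 6, adds to the ketone-like carbonyl of aryl semisquarate 12, and lithium alkoxide 14 is captured as the silyl ether. The other carbonyl of 12 is a vinylogous ester and is much less electrophilic, which sets the regiochemistry of the addition. The precursors are a four-membered ring with one aryl group and a two-carbon vinyl bromide.

**12 ⇒ 7 + 8.** The C6–aryl bond is cut. Aryllithium 9 from bromide 7 adds to squarate 8 to give alkoxide 10. Acylation to trifluoroacetate 11, ionisation and loss of one tert-butyl group give 12. The tert-butyl ester is chosen over methyl or isopropyl because the resulting aryl tert-butyl ether can later be removed by mild acid without touching benzyl ethers.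

**6 ⇒ 4 ⇒ 1 + 2.** The C–Br bond is traced to bromination and dehydrobromination of enol ether 4 via dibromide 5. The alkene of 4 is traced to a Wittig reaction of aldehyde 1 with ylide 3 from phosphonium salt 2. Benzyl is chosen on the enol oxygen so that the C4 oxygen emerges with the same mask as the outer phenols.

## Roads not taken

**Alternative 1:** The outer phenol rings are cut instead of the central one. The starting point would be the bis(arylacetaldehyde) A1, a benzodioxole-bridged central ring that already carries both benzoates. Each aldehyde arm of A1 would undergo acid-catalysed Michael addition to a four-carbon vinyl ketone followed by intramolecular aldol condensation. This forms four C–C bonds and both outer rings as the bis(cyclohexenone) A2, which is then dehydrogenated to the two phenols.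
- Merits: the outer phenols need no protecting groups, no organolithium chemistry is used, and the benzoates are already in place in A2.
- Weak points: A1 presupposes a central ring in which C1/C2 and C4/C5 have already been told apart, so the real problem is moved upstream and left unsolved. A dialdehyde such as A1 self-condenses readily. Two late dehydrogenations of A2 are needed. The methylenedioxy bridge on C4/C5 must finally be cleaved with a boron trihalide in the presence of aryl benzoates.
- Comparison: Alternative 1 is better in protecting-group economy on the outer rings. The chosen plan sets against this the purchase of both outer rings as intact aryl units and a single step that builds the central ring with its oxygen pattern fixed.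

**Alternative 2:** The central ring is cut at C2–C3 and C5–C6. The building block would be the arylpyruvate ester A3. Two molecules of A3 would condense under an alkoxide base, each benzylic carbon being acylated by the ester carbonyl of the other, to give dihydroxyquinone A4.
- Merits: this is the shortest route to the carbon skeleton. It uses the single building block A3 and one ring-forming step, and all four oxygens are in place in A4. In step count to the skeleton it is clearly better than the chosen plan.
- Weak points: A4 is symmetric and stays symmetric after reduction to the hydroquinone level. The target needs one adjacent oxygen pair benzoylated and the other left free, which means a statistical or weakly selective protection of one ortho pair, with air-sensitive leuco intermediates and the risk of acyl scrambling between neighbouring phenols.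
- Comparison: if a clean protection of one catechol pair of reduced A4 were available, Alternative 2 would be the better route. The chosen plan is longer in fragment preparation but the four oxygens are born different (free OH, benzyl, tert-butyl, silyl), so no selective reaction on equivalent hydroxyls is needed.

**Alternative 3:** The two benzoate C–O bonds at C1 and C2 are cut. The 1,2-dibenzoylarene A5 would be treated with a buffered peroxy acid, and double Baeyer–Villiger migration of the central ring from carbon to oxygen would give dibenzoate A6.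
- Merits: both benzoates arrive at the right carbons by construction, distinct from the C4/C5 oxygens, and the endgame from A6 is only desilylation and hydrogenolysis. In the way the esters are placed it is at least as good as the chosen plan.
- Weak points: the hexasubstituted central ring of A5 must migrate in preference to phenyl twice, the second time next to a new ester and out of a twisted, crowded ketone. A strong peroxy acid also meets silyloxy- and benzyloxy-substituted arenes that are easily over-oxidised. The synthesis of the hexasubstituted A5 is a ring-construction problem that the key step does not address.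
- Comparison: the chosen plan builds the ring and differentiates the oxygens in the same thermal, reagent-free step and needs no strong oxidant.

Key step: step 5

## Route

**Step 1**
Reactants: 1 4-(benzyloxy)benzaldehyde; 2 (benzyloxymethyl)triphenylphosphonium chloride
Product: 4 1-(benzyloxy)-4-[2-(benzyloxy)vinyl]benzene (E/Z mixture), via phosphorus ylide 3 (not isolated)
Conditions: KOtBu, THF, 0 °C to rt
Reagents that add atoms: none
Why: Wittig olefination of an aromatic aldehyde with an alkoxymethylene ylide, the benzyl analogue of the methoxymethyl homologation reagent; the E/Z ratio is irrelevant because both isomers give the same dibromide-derived product in step 2.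

**Step 2**
Reactants: 4 1-(benzyloxy)-4-[2-(benzyloxy)vinyl]benzene
Product: 6 (Z)-1-(benzyloxy)-4-[2-(benzyloxy)-1-bromovinyl]benzene, via dibromide 5 (not isolated)
Conditions: Br2 (1.0 equiv), CH2Cl2, −78 °C; then iPr2NEt, −78 °C to rt
Reagents that add atoms: bromine, BrBr
Why: Bromine addition to the enol ether (far more nucleophilic than the benzyloxyarenes) followed by dehydrobromination, the classical route to β-bromo enol ethers; the α-bromo ether ionises to an oxocarbenium ion and the amine removes the acidic benzylic proton, which places bromine on the aryl-bearing carbon. The Z isomer (bromine cis to benzyloxy, aryl trans to oxygen) is expected to predominate, and any E isomer should be removed by chromatography.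

**Step 3**
Reactants: 7 1-(benzyloxy)-4-bromobenzene; 8 di-tert-butyl squarate (3,4-di-tert-butoxycyclobut-3-ene-1,2-dione)
Product: 12 3-[4-(benzyloxy)phenyl]-4-tert-butoxycyclobut-3-ene-1,2-dione, via aryllithium 9 (not isolated), via lithium alkoxide 10 (not isolated), via trifluoroacetate 11 (not isolated)
Conditions: n-BuLi, THF, −78 °C; then 8, −78 °C; then (CF3CO)2O, −78 °C; cold NaHCO3 work-up
Reagents that add atoms: none
Why: Bromine–lithium exchange, 1,2-addition to a squarate carbonyl, then acylative ionisation of the carbinol; the alkoxy-stabilised cation loses one tert-butyl group as isobutene to give the semisquarate, which is the standard squarate-to-3-alkoxy-4-arylcyclobutenedione sequence. Cold quenching keeps the remaining vinylogous tert-butyl ester intact.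

**Step 4**
Reactants: 6 (Z)-1-(benzyloxy)-4-[2-(benzyloxy)-1-bromovinyl]benzene; 12 3-[4-(benzyloxy)phenyl]-4-tert-butoxycyclobut-3-ene-1,2-dione
Product: 15 2-[4-(benzyloxy)phenyl]-4-{(Z)-2-(benzyloxy)-1-[4-(benzyloxy)phenyl]vinyl}-3-tert-butoxy-4-(tert-butyldimethylsilyloxy)cyclobut-2-en-1-one (racemic), via vinyllithium 13 (not isolated), via lithium alkoxide 14 (not isolated)
Conditions: t-BuLi (2 equiv), THF, −78 °C; then 12, −78 °C; then TBSOTf, −78 to −40 °C; NaHCO3 work-up
Reagents that add atoms: tert-butyldimethylsilyl trifluoromethanesulfonate, CC(C)(C)[Si](C)(C)OS(=O)(=O)C(F)(F)F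
Why: Bromine–lithium exchange with retention gives the vinyllithium with lithium cis to the benzyloxy oxygen, the chelated geometry in which β-elimination is slow at −78 °C (as for cis-2-alkoxyvinyllithiums). It adds 1,2 to the ketone-like carbonyl of 12 next to the tert-butoxy-bearing carbon, not to the vinylogous ester carbonyl, and the alkoxide is silylated in the same flask by the silyl triflate. The new carbinol stereocentre is racemic and is destroyed in step 5.

**Step 5**
Reactants: 15 2-[4-(benzyloxy)phenyl]-4-{(Z)-2-(benzyloxy)-1-[4-(benzyloxy)phenyl]vinyl}-3-tert-butoxy-4-(tert-butyldimethylsilyloxy)cyclobut-2-en-1-one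
Product: 18 2-(benzyloxy)-3,6-bis[4-(benzyloxy)phenyl]-5-tert-butoxy-4-(tert-butyldimethylsilyloxy)phenol, via dienylketene 16 (not isolated), via cyclohexadienone 17 (not isolated)
Conditions: PhMe (degassed), 110 °C, argon
Reagents that add atoms: none
Why: Heating opens the cyclobutenone by conrotatory 4π electrocyclic cleavage of the bond between the carbonyl carbon and the silyloxy carbon to give dienylketene 16; the silyloxy donor on the carbinol carbon rotates outward, so the alkenyl group turns inward and ends cis to the ketene. The ketene carbon (future C5) and the benzyloxy-bearing vinyl carbon (future C4) then join in a thermal disrotatory 6π electrocyclisation, which closes the six-membered central ring as cyclohexa-2,4-dienone 17 and forms the C4–C5 bond. The single hydrogen on C4 then moves to oxygen by enolisation to give phenol 18; no neighbouring hydrogen is available for loss of benzyl alcohol, so aromatisation can only occur by tautomerisation. The closest known reaction type is the thermal ring expansion of squarate-derived 4-alkenyl-4-hydroxy- or 4-silyloxycyclobutenones to hydroquinones and their monoethers. No stereocentre survives: the racemic carbinol centre, the enol ether geometry and the transient sp3 carbon of 17 are all erased on aromatisation. The selectivity needed is inward rotation of the alkenyl group, secured by the outward preference of the oxygen substituent; any ketene formed by the other rotation can revert to 15 and re-enter. Neither aryl ring is placed to take part in a competing 6π closure, since no contiguous triene runs from the ketene carbon into either of them. The silyl, tert-butyl and benzyl ethers should tolerate neutral toluene at 110 °C, and oxygen is excluded to protect the electron-rich phenol.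

**Step 6**
Reactants: 18 2-(benzyloxy)-3,6-bis[4-(benzyloxy)phenyl]-5-tert-butoxy-4-(tert-butyldimethylsilyloxy)phenol
Product: 19 1,2-bis(benzyloxy)-3,6-bis[4-(benzyloxy)phenyl]-4-tert-butoxy-5-(tert-butyldimethylsilyloxy)benzene
Conditions: BnBr, K2CO3, DMF (anhydrous), rt
Reagents that add atoms: benzyl bromide, BrCc1ccccc1
Why: Williamson etherification of the only free phenol; the aryl silyl ether is flanked by tert-butoxy and aryl groups and should withstand anhydrous carbonate at room temperature.

**Step 7**
Reactants: 19 1,2-bis(benzyloxy)-3,6-bis[4-(benzyloxy)phenyl]-4-tert-butoxy-5-(tert-butyldimethylsilyloxy)benzene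
Product: 21 4,5-bis(benzyloxy)-3,6-bis[4-(benzyloxy)phenyl]benzene-1,2-diol, via silyloxyphenol 20 (not isolated)
Conditions: CF3CO2H, CH2Cl2, 0 °C; evaporate; then Bu4NF, AcOH, THF, 0 °C, argon
Reagents that add atoms: none
Why: Acidolysis of the aryl tert-butyl ether with loss of isobutene at a temperature where aryl benzyl ethers persist, then fluoride desilylation buffered with acetic acid so that no free phenoxide of the oxidation-prone catechol is exposed; the catechol is taken on at once.

**Step 8**
Reactants: 21 4,5-bis(benzyloxy)-3,6-bis[4-(benzyloxy)phenyl]benzene-1,2-diol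
Product: 22 4,5-bis(benzyloxy)-3,6-bis[4-(benzyloxy)phenyl]-1,2-phenylene dibenzoate
Conditions: BzCl, Et3N, DMAP (cat.), CH2Cl2, 0 °C to rt
Reagents that add atoms: benzoyl chloride, O=C(Cl)c1ccccc1
Why: DMAP-catalysed acylation of both phenols of the catechol; these are the only free hydroxyls, so the benzoates can only land on C1 and C2.

**Step 9**
Reactants: 22 4,5-bis(benzyloxy)-3,6-bis[4-(benzyloxy)phenyl]-1,2-phenylene dibenzoate
Product: 23 4,5-dihydroxy-3,6-bis(4-hydroxyphenyl)-1,2-phenylene dibenzoate (CNP0216579.0)
Conditions: H2 (1 atm), Pd/C (palladium metal on carbon), EtOAc–THF, rt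
Reagents that add atoms: none
Why: Hydrogenolysis of four aryl benzyl ethers under neutral conditions that leave aryl benzoates untouched; each benzoate is flanked by the other benzoate and an aryl-bearing carbon, so no ortho hydroxyl is available for acyl migration.

## Compound list

1 | 4-(benzyloxy)benzaldehyde | O=Cc1ccc(OCc2ccccc2)cc1 | starting material
2 | (benzyloxymethyl)triphenylphosphonium chloride | [Cl-].c1ccc(cc1)[P+](COCc1ccccc1)(c1ccccc1)c1ccccc1 | starting material
3 | (benzyloxymethylidene)triphenyl-λ5-phosphane (ylide) | C(OCc1ccccc1)=P(c1ccccc1)(c1ccccc1)c1ccccc1 | intermediate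
4 | 1-(benzyloxy)-4-[2-(benzyloxy)vinyl]benzene (E/Z mixture) | C(=COCc1ccccc1)c1ccc(OCc2ccccc2)cc1 | intermediate
5 | 1-(benzyloxy)-4-[2-(benzyloxy)-1,2-dibromoethyl]benzene (diastereomer mixture) | BrC(OCc1ccccc1)C(Br)c1ccc(OCc2ccccc2)cc1 | intermediate
6 | (Z)-1-(benzyloxy)-4-[2-(benzyloxy)-1-bromovinyl]benzene | Br/C(c1ccc(OCc2ccccc2)cc1)=C\OCc1ccccc1 | intermediate
7 | 1-(benzyloxy)-4-bromobenzene | Brc1ccc(OCc2ccccc2)cc1 | starting material
8 | di-tert-butyl squarate (3,4-di-tert-butoxycyclobut-3-ene-1,2-dione) | O=C1C(=O)C(OC(C)(C)C)=C1OC(C)(C)C | starting material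
9 | [4-(benzyloxy)phenyl]lithium | [Li]c1ccc(OCc2ccccc2)cc1 | intermediate
10 | lithium 1-[4-(benzyloxy)phenyl]-2,3-di-tert-butoxy-4-oxocyclobut-2-en-1-olate (racemic) | [Li+].[O-]C1(c2ccc(OCc3ccccc3)cc2)C(OC(C)(C)C)=C(OC(C)(C)C)C1=O | intermediate
11 | 1-[4-(benzyloxy)phenyl]-2,3-di-tert-butoxy-4-oxocyclobut-2-en-1-yl trifluoroacetate (racemic) | O=C(OC1(c2ccc(OCc3ccccc3)cc2)C(OC(C)(C)C)=C(OC(C)(C)C)C1=O)C(F)(F)F | intermediate
12 | 3-[4-(benzyloxy)phenyl]-4-tert-butoxycyclobut-3-ene-1,2-dione | O=C1C(=O)C(c2ccc(OCc3ccccc3)cc2)=C1OC(C)(C)C | intermediate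
13 | {2-(benzyloxy)-1-[4-(benzyloxy)phenyl]vinyl}lithium, lithium cis to the benzyloxy group (E by the sequence rule) | [Li]/C(c1ccc(OCc2ccccc2)cc1)=C\OCc1ccccc1 | intermediate
14 | lithium 3-[4-(benzyloxy)phenyl]-1-{(Z)-2-(benzyloxy)-1-[4-(benzyloxy)phenyl]vinyl}-2-tert-butoxy-4-oxocyclobut-2-en-1-olate (racemic) | [Li+].[O-]C1(/C(c2ccc(OCc3ccccc3)cc2)=C\OCc2ccccc2)C(OC(C)(C)C)=C(c2ccc(OCc3ccccc3)cc2)C1=O | intermediate
15 | 2-[4-(benzyloxy)phenyl]-4-{(Z)-2-(benzyloxy)-1-[4-(benzyloxy)phenyl]vinyl}-3-tert-butoxy-4-(tert-butyldimethylsilyloxy)cyclobut-2-en-1-one (racemic) | O=C1C(c2ccc(OCc3ccccc3)cc2)=C(OC(C)(C)C)C1(O[Si](C)(C)C(C)(C)C)/C(c1ccc(OCc2ccccc2)cc1)=C\OCc1ccccc1 | intermediate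
16 | (3Z,5Z)-6-(benzyloxy)-2,5-bis[4-(benzyloxy)phenyl]-3-tert-butoxy-4-(tert-butyldimethylsilyloxy)hexa-1,3,5-trien-1-one (dienylketene) | O=C=C(c1ccc(OCc2ccccc2)cc1)/C(OC(C)(C)C)=C(O[Si](C)(C)C(C)(C)C)\C(c1ccc(OCc2ccccc2)cc1)=C/OCc1ccccc1 | intermediate
17 | 6-(benzyloxy)-2,5-bis[4-(benzyloxy)phenyl]-3-tert-butoxy-4-(tert-butyldimethylsilyloxy)cyclohexa-2,4-dien-1-one (racemic) | O=C1C(c2ccc(OCc3ccccc3)cc2)=C(OC(C)(C)C)C(O[Si](C)(C)C(C)(C)C)=C(c2ccc(OCc3ccccc3)cc2)C1OCc1ccccc1 | intermediate
18 | 2-(benzyloxy)-3,6-bis[4-(benzyloxy)phenyl]-5-tert-butoxy-4-(tert-butyldimethylsilyloxy)phenol | Oc1c(-c2ccc(OCc3ccccc3)cc2)c(OC(C)(C)C)c(O[Si](C)(C)C(C)(C)C)c(-c2ccc(OCc3ccccc3)cc2)c1OCc1ccccc1 | intermediate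
19 | 1,2-bis(benzyloxy)-3,6-bis[4-(benzyloxy)phenyl]-4-tert-butoxy-5-(tert-butyldimethylsilyloxy)benzene | c1ccccc1COc1c(-c2ccc(OCc3ccccc3)cc2)c(OC(C)(C)C)c(O[Si](C)(C)C(C)(C)C)c(-c2ccc(OCc3ccccc3)cc2)c1OCc1ccccc1 | intermediate
20 | 3,4-bis(benzyloxy)-2,5-bis[4-(benzyloxy)phenyl]-6-(tert-butyldimethylsilyloxy)phenol | Oc1c(O[Si](C)(C)C(C)(C)C)c(-c2ccc(OCc3ccccc3)cc2)c(OCc2ccccc2)c(OCc2ccccc2)c1-c1ccc(OCc2ccccc2)cc1 | intermediate
21 | 4,5-bis(benzyloxy)-3,6-bis[4-(benzyloxy)phenyl]benzene-1,2-diol | Oc1c(O)c(-c2ccc(OCc3ccccc3)cc2)c(OCc2ccccc2)c(OCc2ccccc2)c1-c1ccc(OCc2ccccc2)cc1 | intermediate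
22 | 4,5-bis(benzyloxy)-3,6-bis[4-(benzyloxy)phenyl]-1,2-phenylene dibenzoate | O=C(Oc1c(OC(=O)c2ccccc2)c(-c2ccc(OCc3ccccc3)cc2)c(OCc2ccccc2)c(OCc2ccccc2)c1-c1ccc(OCc2ccccc2)cc1)c1ccccc1 | intermediate
23 | 4,5-dihydroxy-3,6-bis(4-hydroxyphenyl)-1,2-phenylene dibenzoate (CNP0216579.0) | O=C(Oc1c(OC(=O)c2ccccc2)c(-c2ccc(O)cc2)c(O)c(O)c1-c1ccc(O)cc1)c1ccccc1 | target

## Step count and risks

Total: 9 steps. Longest linear sequence: 8 steps (steps 1, 2, 4, 5, 6, 7, 8, 9 from aldehyde 1); step 3 is the one-step branch that supplies 12.

**Step 5 (key step).** The 6π closure has to engage a trisubstituted, oxygen-bearing alkene terminus, whose benzyloxy group points inward, in a crowded dienylketene. If closure is slow, the ketene is diverted by dimerisation or capture by adventitious nucleophiles, and prolonged heating invites thermal loss of isobutene from the tert-butoxy group. The fallback sets out from 12 and comes back at 19; it introduces the C4 oxygen after ring formation. The Shapiro precursor N'-{1-[4-(benzyloxy)phenyl]ethylidene}-2,4,6-triisopropylbenzenesulfonohydrazide F1, made from the purchasable aryl methyl ketone, is converted by n-BuLi into {1-[4-(benzyloxy)phenyl]vinyl}lithium F2. Addition to 12 and capture with TBSOTf give 2-[4-(benzyloxy)phenyl]-4-{1-[4-(benzyloxy)phenyl]vinyl}-3-tert-butoxy-4-(tert-butyldimethylsilyloxy)cyclobut-2-en-1-one F3. Thermolysis, now onto an unsubstituted CH2 terminus (the best-precedented case), should give 2,5-bis[4-(benzyloxy)phenyl]-3-tert-butoxy-4-(tert-butyldimethylsilyloxy)phenol F4, with one free ortho position. Ortho-oxygenation with 2-iodoxybenzoic acid gives 3,6-bis[4-(benzyloxy)phenyl]-4-tert-butoxy-5-(tert-butyldimethylsilyloxy)cyclohexa-3,5-diene-1,2-dione F5, reduced in the same flask with Na2S2O4 to 3,6-bis[4-(benzyloxy)phenyl]-4-tert-butoxy-5-(tert-butyldimethylsilyloxy)benzene-1,2-diol F6. Double benzylation (BnBr, K2CO3, degassed DMF) returns to 19.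

**Step 4.** Three things may go wrong. Lithium benzyloxide may be lost from the vinyllithium by β-elimination if the metal is not held cis to oxygen. The nucleophile may attack the vinylogous ester carbonyl or displace tert-butoxide by conjugate addition. Silylation of the crowded tertiary alkoxide may be incomplete, followed by anion-accelerated ring opening on warming. The fallback sets out from 6 and 12 and comes back at 15; it separates C–C bond formation from silylation. The adduct alkoxide is protonated at −78 °C with NH4Cl, and 2-[4-(benzyloxy)phenyl]-4-{(Z)-2-(benzyloxy)-1-[4-(benzyloxy)phenyl]vinyl}-3-tert-butoxy-4-hydroxycyclobut-2-en-1-one F7 is isolated and purified. It is then silylated in a separate operation with TBSOTf and 2,6-lutidine in CH2Cl2 to give 15. If the lithium reagent itself proves to be the weak point, the side-chain oxygen is postponed as in the fallback for step 5.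

**Step 2.** Dehydrobromination may go in the wrong direction or with poor geometric control (bromine trans to the benzyloxy group leads to a lithium reagent prone to elimination), and ring bromination may compete. The fallback sets out from 4 and comes back at 6. Bromo-alkoxylation with N-bromosuccinimide in the presence of benzyl alcohol gives the stable acetal 1-(benzyloxy)-4-[2,2-bis(benzyloxy)-1-bromoethyl]benzene F8, which fixes bromine on the benzylic carbon. Elimination of benzyl alcohol with Me3SiOTf and iPr2NEt then gives 6 under conditions where the geometry can equilibrate through the oxocarbenium ion.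

**Step 7.** The free electron-rich catechol may oxidise to the ortho-quinone during fluoride treatment or work-up, and acid may cause partial loss of benzyl ethers or tert-butylation of an aryl ring. The fallback sets out from 19 and comes back at 22; the catechol is never set free. Buffered fluoride first removes the silyl ether to give 3,4-bis(benzyloxy)-2,5-bis[4-(benzyloxy)phenyl]-6-tert-butoxyphenol F9. This is benzoylated to 3,4-bis(benzyloxy)-2,5-bis[4-(benzyloxy)phenyl]-6-tert-butoxyphenyl benzoate F10. Trifluoroacetic acid then removes the tert-butyl group to give 3,4-bis(benzyloxy)-2,5-bis[4-(benzyloxy)phenyl]-6-hydroxyphenyl benzoate F11, and a second benzoylation gives 22.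

## Further compounds

F1 | step 5 | N'-{1-[4-(benzyloxy)phenyl]ethylidene}-2,4,6-triisopropylbenzenesulfonohydrazide | CC(=NNS(=O)(=O)c1c(C(C)C)cc(C(C)C)cc1C(C)C)c1ccc(OCc2ccccc2)cc1
F2 | step 5 | {1-[4-(benzyloxy)phenyl]vinyl}lithium | [Li]C(=C)c1ccc(OCc2ccccc2)cc1
F3 | step 5 | 2-[4-(benzyloxy)phenyl]-4-{1-[4-(benzyloxy)phenyl]vinyl}-3-tert-butoxy-4-(tert-butyldimethylsilyloxy)cyclobut-2-en-1-one (racemic) | O=C1C(c2ccc(OCc3ccccc3)cc2)=C(OC(C)(C)C)C1(O[Si](C)(C)C(C)(C)C)C(=C)c1ccc(OCc2ccccc2)cc1
F4 | step 5 | 2,5-bis[4-(benzyloxy)phenyl]-3-tert-butoxy-4-(tert-butyldimethylsilyloxy)phenol | Oc1cc(-c2ccc(OCc3ccccc3)cc2)c(O[Si](C)(C)C(C)(C)C)c(OC(C)(C)C)c1-c1ccc(OCc2ccccc2)cc1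
F5 | step 5 | 3,6-bis[4-(benzyloxy)phenyl]-4-tert-butoxy-5-(tert-butyldimethylsilyloxy)cyclohexa-3,5-diene-1,2-dione | O=C1C(=O)C(c2ccc(OCc3ccccc3)cc2)=C(O[Si](C)(C)C(C)(C)C)C(OC(C)(C)C)=C1c1ccc(OCc2ccccc2)cc1
F6 | step 5 | 3,6-bis[4-(benzyloxy)phenyl]-4-tert-butoxy-5-(tert-butyldimethylsilyloxy)benzene-1,2-diol | Oc1c(O)c(-c2ccc(OCc3ccccc3)cc2)c(O[Si](C)(C)C(C)(C)C)c(OC(C)(C)C)c1-c1ccc(OCc2ccccc2)cc1
F7 | step 4 | 2-[4-(benzyloxy)phenyl]-4-{(Z)-2-(benzyloxy)-1-[4-(benzyloxy)phenyl]vinyl}-3-tert-butoxy-4-hydroxycyclobut-2-en-1-one (racemic) | O=C1C(c2ccc(OCc3ccccc3)cc2)=C(OC(C)(C)C)C1(O)/C(c1ccc(OCc2ccccc2)cc1)=C\OCc1ccccc1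
F8 | step 2 | 1-(benzyloxy)-4-[2,2-bis(benzyloxy)-1-bromoethyl]benzene (racemic) | BrC(c1ccc(OCc2ccccc2)cc1)C(OCc1ccccc1)OCc1ccccc1
F9 | step 7 | 3,4-bis(benzyloxy)-2,5-bis[4-(benzyloxy)phenyl]-6-tert-butoxyphenol | Oc1c(OC(C)(C)C)c(-c2ccc(OCc3ccccc3)cc2)c(OCc2ccccc2)c(OCc2ccccc2)c1-c1ccc(OCc2ccccc2)cc1
F10 | step 7 | 3,4-bis(benzyloxy)-2,5-bis[4-(benzyloxy)phenyl]-6-tert-butoxyphenyl benzoate | O=C(Oc1c(OC(C)(C)C)c(-c2ccc(OCc3ccccc3)cc2)c(OCc2ccccc2)c(OCc2ccccc2)c1-c1ccc(OCc2ccccc2)cc1)c1ccccc1
F11 | step 7 | 3,4-bis(benzyloxy)-2,5-bis[4-(benzyloxy)phenyl]-6-hydroxyphenyl benzoate | O=C(Oc1c(O)c(-c2ccc(OCc3ccccc3)cc2)c(OCc2ccccc2)c(OCc2ccccc2)c1-c1ccc(OCc2ccccc2)cc1)c1ccccc1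
A1 | alternative 1 | 4,7-bis(2-oxoethyl)-1,3-benzodioxole-5,6-diyl dibenzoate | O=CCc1c(OC(=O)c2ccccc2)c(OC(=O)c2ccccc2)c(CC=O)c2OCOc12
A2 | alternative 1 | 4,7-bis(4-oxocyclohex-2-en-1-yl)-1,3-benzodioxole-5,6-diyl dibenzoate (diastereomer mixture) | O=C1C=CC(CC1)c1c(OC(=O)c2ccccc2)c(OC(=O)c2ccccc2)c(C2C=CC(=O)CC2)c2OCOc12
A3 | alternative 2 | methyl 3-[4-(benzyloxy)phenyl]-2-oxopropanoate | COC(=O)C(=O)Cc1ccc(OCc2ccccc2)cc1
A4 | alternative 2 | 2,5-bis[4-(benzyloxy)phenyl]-3,6-dihydroxy-1,4-benzoquinone | O=C1C(O)=C(c2ccc(OCc3ccccc3)cc2)C(=O)C(O)=C1c1ccc(OCc2ccccc2)cc1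
A5 | alternative 3 | {3,6-bis[4-(benzyloxy)phenyl]-4,5-bis(tert-butyldimethylsilyloxy)-1,2-phenylene}bis(phenylmethanone) | O=C(c1ccccc1)c1c(C(=O)c2ccccc2)c(-c2ccc(OCc3ccccc3)cc2)c(O[Si](C)(C)C(C)(C)C)c(O[Si](C)(C)C(C)(C)C)c1-c1ccc(OCc2ccccc2)cc1
A6 | alternative 3 | 3,6-bis[4-(benzyloxy)phenyl]-4,5-bis(tert-butyldimethylsilyloxy)-1,2-phenylene dibenzoate | O=C(Oc1c(OC(=O)c2ccccc2)c(-c2ccc(OCc3ccccc3)cc2)c(O[Si](C)(C)C(C)(C)C)c(O[Si](C)(C)C(C)(C)C)c1-c1ccc(OCc2ccccc2)cc1)c1ccccc1
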